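**Retrosynthetic overview**

1. Target 24 ⇒ aromatic Claisen shift (C5–C bond) of the C6–O 1,1-dimethylallyl ether 22 ⇒ phenol 19 (propargylation, semi-hydrogenation) ⇒ protected diaryl ether ester 18.
2. 18 ⇒ ring A aryne (from silyl triflate 9) + ring B phenoxide (from 13) + CO2 + MeI. The feature used: in ring A (C1 CO2Me, C2 O-aryl, C3 H, C4 CH3, C5 prenyl, C6 OH) the aryloxy oxygen and the ester carbon sit on the neighbouring carbons C2 and C1, and C6, on the other side of C1, bears an oxygen that polarises a C1–C2 aryne.
3. 9 ⇐ orcinol (mono-MOM ether, carbamate-directed C-silylation between the two oxygens, triflation); 13 ⇐ 2,4-dimethoxyphenol (ortho-formylation, reduction, O-silylation).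
4. No ring is formed at any stage: both benzene rings are bought and only substituent bonds are made.

Key step: step 8

Remark: the target has no stereocentre. Ring A is numbered C1 (CO2Me), C2 (O-aryl), C3 (H), C4 (CH3), C5 (prenyl), C6 (OH) and ring B C1′ (O), C2′ (CH2O), C4′ and C6′ (OCH3) throughout, also in the names of 21–24.

**Route**

Step 1
Reactants: 1 orcinol (5-methylbenzene-1,3-diol)
Product: 2 3-(methoxymethoxy)-5-methylphenol
Conditions: NaH (1.0 equiv), DMF, 0 °C; MOMCl (1.0 equiv), 0 °C → rt
Reagents that add atoms: chloromethyl methyl ether, COCCl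
Why: Williamson-type O-alkylation of the monosodium phenoxide; the two hydroxyls of orcinol are equivalent, so one equivalent of base and chloride should give the mono-ether as main product, separable from recovered 1 and the bis-ether.

Step 2
Reactants: 2 3-(methoxymethoxy)-5-methylphenol
Product: 3 3-(methoxymethoxy)-5-methylphenyl N-isopropylcarbamate
Conditions: i-PrNCO, Et3N (cat.), CH2Cl2, rt
Reagents that add atoms: isopropyl isocyanate, CC(C)N=C=O
Why: Base-catalysed addition of the phenol to the isocyanate (carbamoylation) runs under conditions that leave the acetal untouched and installs a strong, later easily removed, directing group for lithiation.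

Step 3
Reactants: 3 3-(methoxymethoxy)-5-methylphenyl N-isopropylcarbamate
Product: 7 3-(methoxymethoxy)-5-methyl-2-(trimethylsilyl)phenyl N-isopropylcarbamate, via N-silyl carbamate 4 (not isolated), via aryllithium 5 (not isolated), via bis-silyl carbamate 6 (not isolated)
Conditions: TBSOTf, TMEDA, Et2O, 0 °C → rt; n-BuLi, TMEDA, −78 °C; TMSCl, −78 °C → rt; cold aq. NaHSO4 work-up
Reagents that add atoms: chlorotrimethylsilane, C[Si](C)(C)Cl
Why: Directed ortho-metalation in which transient N-silylation masks the N–H, the C–H between the carbamate and methoxymethoxy oxygens is the most acidic and doubly coordinated site, trapping at −78 °C forestalls the anionic ortho-Fries shift, and the N–Si bond is hydrolysed on work-up.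

Step 4
Reactants: 7 3-(methoxymethoxy)-5-methyl-2-(trimethylsilyl)phenyl N-isopropylcarbamate
Product: 9 3-(methoxymethoxy)-5-methyl-2-(trimethylsilyl)phenyl trifluoromethanesulfonate, via silylphenol 8 (not isolated)
Conditions: DBU, Et2NH, MeCN, 40 °C; then PhNTf2, rt
Reagents that add atoms: N-phenylbis(trifluoromethanesulfonimide), O=S(=O)(N(c1ccccc1)S(=O)(=O)C(F)(F)F)C(F)(F)F
Why: DBU removes the carbamate N–H and the anion expels the phenoxide by E1cB elimination (the isopropyl isocyanate is scavenged by Et2NH as a urea), after which PhNTf2 sulfonylates the phenoxide in the same flask.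

Step 5
Reactants: 10 2,4-dimethoxyphenol
Product: 11 2-hydroxy-3,5-dimethoxybenzaldehyde
Conditions: MgCl2, Et3N, (CH2O)n, MeCN, reflux; aq. HCl work-up
Reagents that add atoms: paraformaldehyde (as formaldehyde), C=O
Why: Magnesium-mediated ortho-formylation of phenols (Casnati–Skattebøl reaction) delivers formaldehyde within a magnesium phenoxide chelate to the only free ortho position, the para position being blocked by methoxy.

Step 6
Reactants: 11 2-hydroxy-3,5-dimethoxybenzaldehyde
Product: 12 2-(hydroxymethyl)-4,6-dimethoxyphenol
Conditions: NaBH4, MeOH, 0 °C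
Reagents that add atoms: none
Why: Borohydride reduction of an aryl aldehyde to the benzylic alcohol is fast at 0 °C and touches nothing else in the molecule.

Step 7
Reactants: 12 2-(hydroxymethyl)-4,6-dimethoxyphenol
Product: 13 2,4-dimethoxy-6-(triisopropylsilyloxymethyl)phenol
Conditions: TIPSCl (1.05 equiv), imidazole, CH2Cl2, 0 °C → rt
Reagents that add atoms: chlorotriisopropylsilane, CC(C)[Si](Cl)(C(C)C)C(C)C
Why: Chemoselective silylation, since the unhindered primary alcohol should react with the bulky chlorosilane much faster than the phenol, which is flanked by two ortho substituents and hydrogen-bonded.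

Step 8
Reactants: 13 2,4-dimethoxy-6-(triisopropylsilyloxymethyl)phenol; 9 3-(methoxymethoxy)-5-methyl-2-(trimethylsilyl)phenyl trifluoromethanesulfonate
Product: 18 methyl 2-[2,4-dimethoxy-6-(triisopropylsilyloxymethyl)phenoxy]-6-(methoxymethoxy)-4-methylbenzoate, via potassium phenoxide 14 (not isolated), via aryne 15 (not isolated), via aryl potassium 16 (not isolated), via potassium carboxylate 17 (not isolated)
Conditions: KH, THF, 0 °C (13 → 14, slight excess over 9); spray-dried KF, 18-crown-6, CO2 (1 atm), THF, 0 °C, slow addition of 9; then MeI, 0 °C → rt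
Reagents that add atoms: carbon dioxide, O=C=O; iodomethane, CI
Why: Proposed new method: fluoride attacks the trimethylsilyl group of 9 and triflate departs to give aryne 15 across C1–C2, whose strained triple bond is polarised inductively by the C6 methoxymethoxy group, so phenoxide 14 should add at the distal carbon C2 and the charge should develop at C1, between two oxygen-bearing carbons, as aryl potassium 16. Because 14 is preformed with KH and the medium holds no O–H or N–H acid, 16 should be captured by dissolved CO2 to give carboxylate 17, which iodomethane esterifies in the same flask by an SN2 reaction that is indifferent to the two ortho substituents. The closest known reaction types are the fluoride-induced O-arylation of phenols with ortho-silylaryl triflates and the three-component coupling of arynes, amines and CO2 to anthranilic acids; what is new is CO2 capture after addition of an anionic oxygen nucleophile. No ring is closed and no stereocentre is formed. The selectivities needed are C2 over C1 attack (secured by the C6 oxygen substituent and the unhindered C3–H side), O- over C-arylation (secured because both ortho positions and the para position of 14 are substituted) and carboxylation over protonation (secured by aprotic conditions, the CO2 atmosphere and slow addition of 9). The primary triisopropylsilyl ether is expected to outlast KF/18-crown-6 at 0 °C, because the aryl–Si bond activated by the ortho triflate is far more fluoride-labile.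

Step 9
Reactants: 18 methyl 2-[2,4-dimethoxy-6-(triisopropylsilyloxymethyl)phenoxy]-6-(methoxymethoxy)-4-methylbenzoate
Product: 19 methyl 2-[2-(hydroxymethyl)-4,6-dimethoxyphenoxy]-6-hydroxy-4-methylbenzoate
Conditions: HCl (1.25 M in MeOH), 40 °C
Reagents that add atoms: none
Why: Acid-catalysed acetal exchange and silyl ether methanolysis remove both protecting groups at once, while the methyl ester is degenerate in methanol and the benzylic alcohol, whose cation is only weakly stabilised (both methoxy groups are meta to it), should resist solvolysis.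

Step 10
Reactants: 19 methyl 2-[2-(hydroxymethyl)-4,6-dimethoxyphenoxy]-6-hydroxy-4-methylbenzoate; 20 3-chloro-3-methylbut-1-yne
Product: 21 methyl 2-[2-(hydroxymethyl)-4,6-dimethoxyphenoxy]-4-methyl-6-[(2-methylbut-3-yn-2-yl)oxy]benzoate
Conditions: K2CO3, KI (cat.), CuI (cat.), acetone, 55 °C
Reagents that add atoms: none
Why: Copper-catalysed O-alkylation of a phenoxide with a tertiary propargylic chloride (through a copper acetylide/allenylidene) forms the tertiary ether, and K2CO3 ionises only the phenol, so the benzylic alcohol stays free.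

Step 11
Reactants: 21 methyl 2-[2-(hydroxymethyl)-4,6-dimethoxyphenoxy]-4-methyl-6-[(2-methylbut-3-yn-2-yl)oxy]benzoate
Product: 22 methyl 2-[2-(hydroxymethyl)-4,6-dimethoxyphenoxy]-4-methyl-6-[(2-methylbut-3-en-2-yl)oxy]benzoate
Conditions: H2 (1 atm), Pd/CaCO3 poisoned with Pb(OAc)2, quinoline, EtOAc, rt
Reagents that add atoms: none
Why: Semi-hydrogenation over lead-poisoned palladium (Lindlar reduction) should stop at the terminal alkene without hydrogenolysis of the benzylic alcohol or the aryl ethers.

Step 12
Reactants: 22 methyl 2-[2-(hydroxymethyl)-4,6-dimethoxyphenoxy]-4-methyl-6-[(2-methylbut-3-en-2-yl)oxy]benzoate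
Product: 24 methyl 2-[2-(hydroxymethyl)-4,6-dimethoxyphenoxy]-6-hydroxy-4-methyl-5-(3-methylbut-2-enyl)benzoate (CNP0583011.0), via dienone 23 (not isolated)
Conditions: PhNEt2, 130 °C
Reagents that add atoms: none
Why: Aromatic Claisen rearrangement in which the [3,3] shift can only end productively at C5 because C1 carries the ester, the allyl unit is inverted so that the tertiary ether carbon becomes the trisubstituted alkene terminus of a linear prenyl group, and dienone 23 tautomerises to the phenol.

**Compound list**

1 | orcinol (5-methylbenzene-1,3-diol) | Cc1cc(O)cc(O)c1 | starting material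
2 | 3-(methoxymethoxy)-5-methylphenol | COCOc1cc(C)cc(O)c1 | intermediate
3 | 3-(methoxymethoxy)-5-methylphenyl N-isopropylcarbamate | COCOc1cc(C)cc(OC(=O)NC(C)C)c1 | intermediate
4 | 3-(methoxymethoxy)-5-methylphenyl N-(tert-butyldimethylsilyl)-N-isopropylcarbamate | COCOc1cc(C)cc(OC(=O)N(C(C)C)[Si](C)(C)C(C)(C)C)c1 | intermediate
5 | 2-lithio derivative of 4 (lithium on the carbon between the two oxygens) | [Li]c1c(OCOC)cc(C)cc1OC(=O)N(C(C)C)[Si](C)(C)C(C)(C)C | intermediate
6 | 3-(methoxymethoxy)-5-methyl-2-(trimethylsilyl)phenyl N-(tert-butyldimethylsilyl)-N-isopropylcarbamate | COCOc1cc(C)cc(OC(=O)N(C(C)C)[Si](C)(C)C(C)(C)C)c1[Si](C)(C)C | intermediate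
7 | 3-(methoxymethoxy)-5-methyl-2-(trimethylsilyl)phenyl N-isopropylcarbamate | COCOc1cc(C)cc(OC(=O)NC(C)C)c1[Si](C)(C)C | intermediate
8 | 3-(methoxymethoxy)-5-methyl-2-(trimethylsilyl)phenol | COCOc1cc(C)cc(O)c1[Si](C)(C)C | intermediate
9 | 3-(methoxymethoxy)-5-methyl-2-(trimethylsilyl)phenyl trifluoromethanesulfonate | COCOc1cc(C)cc(OS(=O)(=O)C(F)(F)F)c1[Si](C)(C)C | intermediate
10 | 2,4-dimethoxyphenol | COc1ccc(O)c(OC)c1 | starting material
11 | 2-hydroxy-3,5-dimethoxybenzaldehyde | COc1cc(C=O)c(O)c(OC)c1 | intermediate
12 | 2-(hydroxymethyl)-4,6-dimethoxyphenol | COc1cc(CO)c(O)c(OC)c1 | intermediate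
13 | 2,4-dimethoxy-6-(triisopropylsilyloxymethyl)phenol | COc1cc(CO[Si](C(C)C)(C(C)C)C(C)C)c(O)c(OC)c1 | intermediate
14 | potassium 2,4-dimethoxy-6-(triisopropylsilyloxymethyl)phenoxide | [K+].[O-]c1c(CO[Si](C(C)C)(C(C)C)C(C)C)cc(OC)cc1OC | intermediate
15 | 3-(methoxymethoxy)-5-methylbenzyne (aryne across C1–C2 of ring A) | COCOC1=CC(C)=CC#C1 | intermediate
16 | potassium 2-[2,4-dimethoxy-6-(triisopropylsilyloxymethyl)phenoxy]-6-(methoxymethoxy)-4-methylphenyl (C1 carbanion) | [K+].COCOc1cc(C)cc(Oc2c(CO[Si](C(C)C)(C(C)C)C(C)C)cc(OC)cc2OC)[c-]1 | intermediate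
17 | potassium 2-[2,4-dimethoxy-6-(triisopropylsilyloxymethyl)phenoxy]-6-(methoxymethoxy)-4-methylbenzoate | [K+].[O-]C(=O)c1c(Oc2c(CO[Si](C(C)C)(C(C)C)C(C)C)cc(OC)cc2OC)cc(C)cc1OCOC | intermediate
18 | methyl 2-[2,4-dimethoxy-6-(triisopropylsilyloxymethyl)phenoxy]-6-(methoxymethoxy)-4-methylbenzoate | COC(=O)c1c(Oc2c(CO[Si](C(C)C)(C(C)C)C(C)C)cc(OC)cc2OC)cc(C)cc1OCOC | intermediate
19 | methyl 2-[2-(hydroxymethyl)-4,6-dimethoxyphenoxy]-6-hydroxy-4-methylbenzoate | COC(=O)c1c(Oc2c(CO)cc(OC)cc2OC)cc(C)cc1O | intermediate
20 | 3-chloro-3-methylbut-1-yne | CC(C)(Cl)C#C | starting material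
21 | methyl 2-[2-(hydroxymethyl)-4,6-dimethoxyphenoxy]-4-methyl-6-[(2-methylbut-3-yn-2-yl)oxy]benzoate | COC(=O)c1c(Oc2c(CO)cc(OC)cc2OC)cc(C)cc1OC(C)(C)C#C | intermediate
22 | methyl 2-[2-(hydroxymethyl)-4,6-dimethoxyphenoxy]-4-methyl-6-[(2-methylbut-3-en-2-yl)oxy]benzoate | COC(=O)c1c(Oc2c(CO)cc(OC)cc2OC)cc(C)cc1OC(C)(C)C=C | intermediate
23 | methyl 2-[2-(hydroxymethyl)-4,6-dimethoxyphenoxy]-4-methyl-5-(3-methylbut-2-enyl)-6-oxocyclohexa-1,3-diene-1-carboxylate (racemic at C5, transient) | COC(=O)C1=C(Oc2c(CO)cc(OC)cc2OC)C=C(C)C(CC=C(C)C)C1=O | intermediate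
24 | methyl 2-[2-(hydroxymethyl)-4,6-dimethoxyphenoxy]-6-hydroxy-4-methyl-5-(3-methylbut-2-enyl)benzoate | COC(=O)c1c(Oc2c(CO)cc(OC)cc2OC)cc(C)c(CC=C(C)C)c1O | target

**Step count and risks**

Total step count: 12. Longest linear sequence: 9 steps (orcinol 1 → 24 through steps 1–4 and 8–12); the ring B branch adds 3 steps (5–7).

Steps most likely to fail:

Step 8 (proposed new method). The C1 carbanion of 16 may be protonated before it meets CO2 (by adventitious water, the crown ether, or internal transfer from the benzylic CH2 of ring B), or fluoride may slowly strip the silyl ether. The fallback makes the two bonds one after the other by known chemistry. It sets out from 13 and 9, which are combined under standard fluoride conditions for phenol O-arylation (CsF, MeCN, rt), where the solvent protonates C1, to give the diaryl ether triisopropyl{[3,5-dimethoxy-2-(3-(methoxymethoxy)-5-methylphenoxy)phenyl]methoxy}silane F1. Directed ortho-lithiation of F1 (n-BuLi, TMEDA, THF, −78 → 0 °C) should occur at ring A C1, the site between the methoxymethoxy and aryloxy oxygens and next to the strongest directing group, to give the C1-lithiated diaryl ether F2. Quenching with methyl chloroformate at −78 °C returns to the route at 18.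

Step 10. O-Alkylation of the ester-hydrogen-bonded C6 hydroxyl may be sluggish, with dehydrochlorination of the tertiary chloride to the enyne taking over. The fallback sets out from 19 and uses decarboxylative allylic etherification with tert-butyl 2-methylbut-3-en-2-yl carbonate and Pd(PPh3)4 (zerovalent palladium) in THF at 0 °C. The phenoxide attacks the π-(1,1-dimethylallyl)palladium intermediate at its more substituted terminus under kinetic control. This gives the tertiary allyl ether directly and comes back to the route at 22, so that 21 and step 11 are bypassed.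

Step 12. On heating, the tertiary allyl ether may fragment (loss of isoprene back to 19), or the ortho-prenyl phenol may cyclise to a chroman, in competition with the [3,3] shift. The fallback sets out from 19, which is O-alkylated with 1-bromo-3-methylbut-2-ene (K2CO3, acetone) to the linear prenyl ether methyl 2-[2-(hydroxymethyl)-4,6-dimethoxyphenoxy]-4-methyl-6-[(3-methylbut-2-enyl)oxy]benzoate F3. Treatment of F3 with montmorillonite K10 clay in CH2Cl2 at 0 °C → rt should bring about the known clay-promoted [1,3] oxygen-to-carbon prenyl shift to the free ortho position C5, and this comes back to the route at 24.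

**Further compounds**

F1 | step 8 | triisopropyl{[3,5-dimethoxy-2-(3-(methoxymethoxy)-5-methylphenoxy)phenyl]methoxy}silane | COCOc1cc(C)cc(Oc2c(CO[Si](C(C)C)(C(C)C)C(C)C)cc(OC)cc2OC)c1
F2 | step 8 | C1-lithiated diaryl ether (2-lithio derivative of F1 between the methoxymethoxy and aryloxy groups) | [Li]c1c(OCOC)cc(C)cc1Oc1c(CO[Si](C(C)C)(C(C)C)C(C)C)cc(OC)cc1OC
F0 | step 10 | none | none
F3 | step 12 | methyl 2-[2-(hydroxymethyl)-4,6-dimethoxyphenoxy]-4-methyl-6-[(3-methylbut-2-enyl)oxy]benzoate | COC(=O)c1c(Oc2c(CO)cc(OC)cc2OC)cc(C)cc1OCC=C(C)C
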